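## Structural features

The target is a propan-1-one. Its C1 carbonyl belongs to a 2-hydroxy-4-methoxyphenyl ketone, its C2 methine carries a 7-hydroxychromon-3-yl ring through chromone C3, and its C3 methine carries two identical 4-hydroxyphenyl rings. C2 is the only stereocentre; with the priorities acyl > chromon-3-yl > diarylmethyl the drawn arrangement is R, and because the two aryl groups on C3 are the same there is no neighbouring stereocentre and no relative configuration to control. The C2–H bond is the fragile point: it is α to an aryl ketone and sits on the α-carbon of the chromone enone, so it is acidic and epimerises under base once both flanking groups are present. The pyranone ring is a second weak point, because hydroxide, amines and thiolates add at chromone C2 and open it; in addition four phenols must be carried masked while the 4-methoxy group stays. The real difficulty is to crowd three bulky units around one tertiary, enolisable carbon in a single absolute configuration and to keep that configuration to the end. The plan exploits the fact that the ring oxygen O1 and the carbonyl carbon C4 of the chromone stand on adjacent benzene carbons, C8a and C4a. One carboxylic acid can hand its oxygen and its acyl carbon to the two carbons of an aryne, so the benzo ring can be joined to a chain whose stereocentre is at that moment only α to an ester. The 7-oxygen lies para to C4a, and a chlorine at the future C5 (ortho to C4a) can steer that union and leave again together with the benzyl groups.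

## Logic of the disconnections

29 ⇒ 28. The four benzyl C–O bonds and the C5–Cl bond are restored. All phenols then carry one kind of protecting group and the temporary director leaves in the same operation, so the last step makes no skeletal bond. The demand is that hydrogen removes benzyl and chlorine before it touches the chromone C2=C3 bond, and that the medium is not basic enough to epimerise C2.

28 ⇒ 27 + 23. The bond between the C1 carbonyl and its aryl ring is cut. The ketone is introduced last because the C2–H bond reaches its full acidity only when ketone and chromone are both present. This removes the fourth aromatic ring and lets it arrive as 23 with its hydroxyl already masked. The forward step must be an acyl coupling that needs no base and tolerates a hindered acyl group and an ortho-substituted boron partner.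

23 ⇒ 20 ⇒ 19. The C–B bond goes back to a C–Br bond (through 21 and 22) and the benzyl ether to a phenol. The demand is only that halogen–metal exchange is faster than benzylic deprotonation.

27 ⇒ 26. The O1–C2 and C2–C3 bonds of the pyranone are cut, which removes C2 as a one-carbon electrophile and reveals an o-hydroxyaryl ketone with an α-methylene group. This is the ring-forming step of the route; it must run under acidic, nucleophile-free conditions so that the thioester and the stereocentre survive, and it must reach a methylene next to a congested carbon.

26 ⇒ 25. The acyl–S bond is exchanged for an acyl–O bond. A thioester or the imide cannot be carried through the aryne step, because the neighbouring carboxylate would expel the thiolate or the imide nitrogen through a five-membered anhydride. A thioester should equally not be made after the chromone exists, because thiolates add to chromone C2. The exchange is therefore placed between the two events and has to work on a hindered ester beside a chelated phenol ketone.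

25 ⇒ 12 + 18 (through 24). The aryl–acyl bond C4a–C4 and the aryl–oxygen bond C8a–O1 are cut together; both go back to the single carboxyl group of 12 and to the two carbons of 24. This separates the whole benzo ring from the stereodefined chain, and it is the strategic simplification. The forward step must add oxygen to the aryne carbon remote from chlorine, must transfer the acyl group faster than the aryl anion is protonated or loses chloride, and must leave the ester-bound stereocentre alone. The methyl ester of 12 is kept as the spectator because it resists the neighbouring carboxylate.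

12 ⇒ 11 ⇒ 10. The free acid goes back to its tert-butyl ester and the methyl ester to the acyl oxazolidinone. These two operations differentiate the two carboxyl groups (acid on the methylene arm, ester on the stereocentre); they must be mild enough not to epimerise the α-carbon.

10 ⇒ 7 + 8 (through 9). The bond between the stereocentre and the CH2CO2 arm is cut. This is where the absolute configuration is set, by auxiliary-controlled enolate alkylation; the demand is high facial selectivity on a β-branched enolate.

7 ⇒ 4 + 5 (through 6), and 4 ⇒ 1 + 2 (through 3). One C3–aryl bond is cut as a conjugate addition and the N-acyl bond as an acylation. Since the two aryl groups are identical the conjugate addition creates no stereocentre, so this is the shortest way to the diarylpropanoyl imide.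

18 ⇒ 15 ⇒ 14 ⇒ 13 (through 16 and 17). The S–O bond, the C–Si bond (from C–Br by an oxygen-to-carbon silyl shift), the C–Br bond and the C–Cl bond are removed in turn. Each halogenation must go ortho to the free hydroxyl and not ortho to the benzyl ether.

## Other disconnections considered

Alternative 1: Both C3–aryl bonds and the C2–H bond are cut. Forward, the hydroxymethylene ketone A1 would condense with two molecules of phenol A2 under a chiral phosphoric acid: hydroxyalkylation at the formyl carbon, dehydration to a conjugated acceptor, a second para-arylation, and protonation of the resulting enol at C2, to give A3.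
- In its favour: two C–C bonds, the diarylmethyl unit and the stereocentre arise in one operation from an unprotected phenol; no auxiliary and no halogen director are needed.
- Against it: para versus ortho (and oxygen) alkylation of A2 must be controlled twice; the configuration rests on protonation of an acyclic, fully substituted enol; and A3 carries its labile C2–H in the same acidic medium that made it, so the configuration could be lost again. A3 also needs a selective ortho demethylation beside the retained 4-methoxy group.
- Comparison: on step economy Alternative 1 is clearly the better plan, and on structure it is the equal of the chosen plan in leaving the chromone untouched and better in needing no chlorine. On mechanism the chosen plan is safer, because its stereocentre is set by a predictable auxiliary-controlled alkylation at the ester stage and meets the acidic ketone environment only in the last two steps.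

Alternative 2: The chromone C3–C4 bond is cut at the chromanone oxidation level. Forward, a chiral triazolylidene would convert the aldehyde-tethered E-enone A4 into A5 by an intramolecular Stetter reaction (6-exo-trig addition of the acyl anion equivalent, then protonation of the enolate).
- In its favour: asymmetric Stetter closure to chroman-4-ones is an established catalytic reaction; ring and stereocentre come from one step; no directing halogen is needed.
- Against it: the acceptor in A4 is a trisubstituted enone with a very bulky α-substituent; the side-chain configuration depends on a diastereoselective protonation; and A5 must still be dehydrogenated to the chromone. That oxidation discards the ring stereocentre and has to be done next to the C–H bond that is then most acidic. A4 also needs a geometrically defined trisubstituted enone, which is long to assemble.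
- Comparison: the two plans are equal in that each builds the pyranone around a carbon at the benzoyl level, and Alternative 2 is better in using catalytic rather than auxiliary induction. It is weaker in the late oxidation and in precursor assembly, and the step count is unlikely to be lower.

Alternative 3: Two bonds of the 2-hydroxy-4-methoxyphenyl ring are cut. Forward, the terminal ynone A6 and Brassard's diene A7 would undergo a [4+2] cycloaddition and aromatise by elimination to give A8.
- In its favour: the regiochemistry follows from the polarisation of A7 (its nucleophilic terminal carbon bonds to the alkyne terminus), so no temporary director is needed. The chelated hydroxyl and the methoxy group appear in the right places without a protecting group or a cross-coupling. On this point Alternative 3 is better than the way the chosen plan introduces the ketone ring.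
- Against it: A6 carries the stereocentre α to an ynone and on chromone C3, which is more acidic than any intermediate of the chosen route; the thermal cycloaddition and the elimination both threaten it. A6 is also a reactive conjugate acceptor and must itself be made enantiopure by other means.
- Comparison: the plans are equal in that neither key step creates the stereocentre. The chosen plan keeps that centre at the ester or thioester level until the ketone is made under neutral conditions, whereas Alternative 3 exposes it in its most labile form for several steps. Step economy is comparable.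

Key step: step 11

Assumption: 1, 2, 5, 8, 13 and 19 are taken as commercial. The configurations were rechecked: 12 and 25 are (S) and lead to (R)-29 without any change at the stereocentre, the descriptor switching in step 13 only because the chromone carbon outranks the diarylmethyl carbon.

## Route

Step 1
Reactants: 1 (E)-3-[4-(benzyloxy)phenyl]prop-2-enoic acid; 2 (S)-4-benzyl-1,3-oxazolidin-2-one
Product: 4 (S)-4-benzyl-3-{(E)-3-[4-(benzyloxy)phenyl]prop-2-enoyl}-1,3-oxazolidin-2-one, via mixed pivalic anhydride 3 (not isolated)
Conditions: PivCl, Et3N, THF, −20 °C; then LiCl, 2, −20 °C → rt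
Reagents that add atoms: none
Why: N-acylation of an oxazolidinone through a mixed pivalic anhydride; the hindered pivaloyl carbonyl is not attacked, and LiCl with Et3N makes the oxazolidinone nucleophilic enough without a strong base, so the E-alkene is untouched.

Step 2
Reactants: 4 (S)-4-benzyl-3-{(E)-3-[4-(benzyloxy)phenyl]prop-2-enoyl}-1,3-oxazolidin-2-one; 5 1-(benzyloxy)-4-bromobenzene
Product: 7 (S)-4-benzyl-3-{3,3-bis[4-(benzyloxy)phenyl]propanoyl}-1,3-oxazolidin-2-one, via aryl Grignard reagent 6 (not isolated)
Conditions: 5, Mg, THF, 40 °C; then CuBr·SMe2, THF–Me2S, −40 °C; 4, −40 → −10 °C; aq. NH4Cl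
Reagents that add atoms: none
Why: Copper-mediated conjugate addition of an aryl Grignard reagent to an N-enoyl oxazolidinone; copper suppresses 1,2-addition, and because the β-carbon ends with two identical aryl groups no stereocentre arises.

Step 3
Reactants: 7 (S)-4-benzyl-3-{3,3-bis[4-(benzyloxy)phenyl]propanoyl}-1,3-oxazolidin-2-one; 8 tert-butyl bromoacetate
Product: 10 tert-butyl (S)-3-{[(S)-4-benzyl-2-oxo-1,3-oxazolidin-3-yl]carbonyl}-4,4-bis[4-(benzyloxy)phenyl]butanoate, via sodium enolate 9 (not isolated)
Conditions: NaN(SiMe3)2, THF, −78 °C; then 8, −78 → −45 °C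
Reagents that add atoms: none
Why: Evans auxiliary-directed enolate alkylation; the chelated Z-enolate is covered on one face by the 4-benzyl group and the reactive α-bromo ester enters from the other, which with the (S)-auxiliary gives the (S)-configured centre (diarylmethyl outranks the new CH2CO2 arm); any minor diastereomer is separable at this stage.

Step 4
Reactants: 10 tert-butyl (S)-3-{[(S)-4-benzyl-2-oxo-1,3-oxazolidin-3-yl]carbonyl}-4,4-bis[4-(benzyloxy)phenyl]butanoate
Product: 11 4-tert-butyl 1-methyl (S)-2-{bis[4-(benzyloxy)phenyl]methyl}butanedioate
Conditions: MeMgBr, MeOH, 0 °C → rt; aq. NH4Cl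
Reagents that add atoms: methanol, CO
Why: Transesterification of an N-acyl oxazolidinone with methoxymagnesium bromide; magnesium chelation of the two imide carbonyls directs methoxide to the exocyclic one, the weakly basic medium should leave the α-stereocentre and the tert-butyl ester alone, and the auxiliary is recovered.

Step 5
Reactants: 11 4-tert-butyl 1-methyl (S)-2-{bis[4-(benzyloxy)phenyl]methyl}butanedioate
Product: 12 (S)-4,4-bis[4-(benzyloxy)phenyl]-3-(methoxycarbonyl)butanoic acid
Conditions: TFA, CH2Cl2, 0 °C → rt
Reagents that add atoms: none
Why: Acidolysis of a tert-butyl ester by alkyl–oxygen cleavage; the methyl ester, the aryl benzyl ethers and the stereocentre are inert to short exposure to TFA.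

Step 6
Reactants: 13 4-(benzyloxy)phenol
Product: 14 4-(benzyloxy)-2-chlorophenol
Conditions: SO2Cl2, diisobutylamine (cat.), toluene, 50 °C
Reagents that add atoms: sulfuryl chloride, O=S(=O)(Cl)Cl
Why: Amine-catalysed ortho-chlorination of a phenol (electrophilic aromatic substitution); the free hydroxyl activates more strongly than the benzyl ether and the hydrogen-bonded catalyst delivers chlorine next to it, while one equivalent of reagent limits dichlorination.

Step 7
Reactants: 14 4-(benzyloxy)-2-chlorophenol
Product: 15 4-(benzyloxy)-2-bromo-6-chlorophenol
Conditions: NBS, diisopropylamine (cat.), CH2Cl2, 0 °C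
Reagents that add atoms: N-bromosuccinimide, O=C1CCC(=O)N1Br
Why: Ortho-bromination of a phenol (electrophilic aromatic substitution); the one position still ortho to the hydroxyl is the most activated, and the para position is blocked.

Step 8
Reactants: 15 4-(benzyloxy)-2-bromo-6-chlorophenol
Product: 18 4-(benzyloxy)-2-chloro-6-(trimethylsilyl)phenyl trifluoromethanesulfonate, via aryl trimethylsilyl ether 16 (not isolated), via lithium phenoxide 17 (not isolated)
Conditions: HN(SiMe3)2, THF, 65 °C, evaporate; n-BuLi, THF, −100 → −78 °C; Tf2O, −78 °C → rt
Reagents that add atoms: hexamethyldisilazane, C[Si](C)(C)N[Si](C)(C)C; trifluoromethanesulfonic anhydride, O=S(=O)(OS(=O)(=O)C(F)(F)F)C(F)(F)F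
Why: O-silylation, bromine–lithium exchange with retro-Brook (oxygen-to-carbon) silyl shift, then O-triflation of the phenoxide, the standard one-pot route to o-silylaryl triflates; exchange at bromine is far faster than at chlorine or than benzylic deprotonation at this temperature.

Step 9
Reactants: 19 2-bromo-5-methoxyphenol
Product: 20 2-(benzyloxy)-1-bromo-4-methoxybenzene
Conditions: BnBr, K2CO3, DMF, rt
Reagents that add atoms: benzyl bromide, BrCc1ccccc1
Why: Williamson ether synthesis on a phenoxide; benzyl is chosen so that this hydroxyl is released in the final hydrogenolysis without a step of its own.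

Step 10
Reactants: 20 2-(benzyloxy)-1-bromo-4-methoxybenzene
Product: 23 [2-(benzyloxy)-4-methoxyphenyl]boronic acid, via aryllithium 21 (not isolated), via lithium triisopropyl borate 22 (not isolated)
Conditions: n-BuLi, THF, −78 °C; B(OCHMe2)3, −78 °C → rt; 1 M HCl
Reagents that add atoms: triisopropyl borate, CC(C)OB(OC(C)C)OC(C)C; water, O
Why: Bromine–lithium exchange, borylation with a trialkyl borate and hydrolysis; exchange outruns benzylic deprotonation at −78 °C and the ortho-alkoxy group stabilises the aryllithium.

Step 11
Reactants: 12 (S)-4,4-bis[4-(benzyloxy)phenyl]-3-(methoxycarbonyl)butanoic acid; 18 4-(benzyloxy)-2-chloro-6-(trimethylsilyl)phenyl trifluoromethanesulfonate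
Product: 25 methyl (S)-4-[4-(benzyloxy)-2-chloro-6-hydroxyphenyl]-2-{bis[4-(benzyloxy)phenyl]methyl}-4-oxobutanoate, via aryne 24 (not isolated)
Conditions: CsF, THF, sealed tube, 125 °C
Reagents that add atoms: none
Why: Fluoride removes the silyl group of 18 and loss of triflate gives aryne 24; the caesium carboxylate of 12 adds through oxygen to the aryne carbon remote from chlorine, because the inductively withdrawing halogen distorts the triple bond so that this end is the more electrophilic and the charge develops next to chlorine. The aryl anion then attacks the carbonyl of the aryl ester just formed through a four-membered tetrahedral intermediate, whose C–O bond breaks to leave the ortho-acyl phenoxide, so that the aryne is formally inserted into the acid C–O bond. The closest known reaction type is exactly this one: insertion of arynes from o-silylaryl triflates into the C–O bond of carboxylic acids to give o-hydroxyaryl ketones, in which 3-substituted arynes react with high regiocontrol. No ring closes and no stereocentre is made; the aryl–oxygen and aryl–acyl bonds form on neighbouring carbons. The step needs regioselective addition, which the chlorine secures (the remote benzyloxy group, meta to the attacked carbon, exerts only a small opposing inductive bias), and it needs the acyl shift to outrun protonation and chloride loss, which the aprotic medium and the proximity of the ester carbonyl favour. Attack on the distant methyl ester would need a seven-membered transition state and is not expected to compete. The existing stereocentre is α only to the methyl ester, a carbon acid too weak for fluoride, carboxylate or phenoxide to enolise at a significant rate, so it should be carried through unchanged as (S).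

Step 12
Reactants: 25 methyl (S)-4-[4-(benzyloxy)-2-chloro-6-hydroxyphenyl]-2-{bis[4-(benzyloxy)phenyl]methyl}-4-oxobutanoate
Product: 26 S-ethyl (S)-4-[4-(benzyloxy)-2-chloro-6-hydroxyphenyl]-2-{bis[4-(benzyloxy)phenyl]methyl}-4-oxobutanethioate
Conditions: Me3Al, EtSH, CH2Cl2, 0 °C → rt; aq. HCl
Reagents that add atoms: ethanethiol, CCS
Why: Ester-to-thioester exchange with dimethylaluminium ethanethiolate; the oxophilic aluminium activates the ester and takes up methoxide while sulfur is delivered under non-basic conditions, the phenol is only converted into its aluminium phenoxide, and the chelated, doubly ortho-substituted ketone is too hindered to react; at this point no carboxylate remains to expel the thiolate and no chromone is yet present to accept it.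

Step 13
Reactants: 26 S-ethyl (S)-4-[4-(benzyloxy)-2-chloro-6-hydroxyphenyl]-2-{bis[4-(benzyloxy)phenyl]methyl}-4-oxobutanethioate
Product: 27 S-ethyl (R)-2-[7-(benzyloxy)-5-chloro-4-oxo-4H-chromen-3-yl]-3,3-bis[4-(benzyloxy)phenyl]propanethioate
Conditions: BF3·OEt2, DMF, rt; then MsCl, 60 °C; aq. NaOAc
Reagents that add atoms: N,N-dimethylformamide, CN(C)C=O
Why: Vilsmeier–Haack-type formylation and cyclisation of an o-hydroxyaryl ketone, the one-carbon closure used for 3-substituted chromones; boron chelation makes the α-methylene nucleophilic, the iminium reagent from DMF and MsCl supplies C2, the phenol oxygen closes onto it and dimethylamine is lost; the medium is acidic and free of nucleophiles, so the thioester and the stereocentre (now R by priority only) should survive.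

Step 14
Reactants: 27 S-ethyl (R)-2-[7-(benzyloxy)-5-chloro-4-oxo-4H-chromen-3-yl]-3,3-bis[4-(benzyloxy)phenyl]propanethioate; 23 [2-(benzyloxy)-4-methoxyphenyl]boronic acid
Product: 28 (R)-1-[2-(benzyloxy)-4-methoxyphenyl]-2-[7-(benzyloxy)-5-chloro-4-oxo-4H-chromen-3-yl]-3,3-bis[4-(benzyloxy)phenyl]propan-1-one
Conditions: Pd2(dba)3 (cat.), P(2-furyl)3, Cu(O2CC4H3S) (copper thiophene-2-carboxylate), THF, 50 °C
Reagents that add atoms: none
Why: Liebeskind–Srogl thioester–boronic acid coupling; zerovalent palladium inserts into the C–S bond while the copper carboxylate binds sulfur and activates boron, so no base is needed, which is what the acidic C2–H of the product requires; the aryl chloride should not undergo oxidative addition with this catalyst at 50 °C.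

Step 15
Reactants: 28 (R)-1-[2-(benzyloxy)-4-methoxyphenyl]-2-[7-(benzyloxy)-5-chloro-4-oxo-4H-chromen-3-yl]-3,3-bis[4-(benzyloxy)phenyl]propan-1-one
Product: 29 (R)-2-(7-hydroxy-4-oxo-4H-chromen-3-yl)-1-(2-hydroxy-4-methoxyphenyl)-3,3-bis(4-hydroxyphenyl)propan-1-one
Conditions: H2 (1 atm), Pd/C, NaOAc, EtOAc–MeOH, rt
Reagents that add atoms: none
Why: Catalytic hydrogenolysis of four aryl benzyl ethers together with hydrodechlorination of the aryl chloride, which is activated by the peri carbonyl; acetate only buffers the HCl released, and the 3-substituted chromone double bond and the chelated aryl ketone should be reduced much more slowly, so the reaction is stopped once chlorine is gone.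

## Compound list

1 | (E)-3-[4-(benzyloxy)phenyl]prop-2-enoic acid | O=C(O)/C=C/c1ccc(OCc2ccccc2)cc1 | starting material
2 | (S)-4-benzyl-1,3-oxazolidin-2-one | O=C1N[C@@H](Cc2ccccc2)CO1 | starting material
3 | (E)-3-[4-(benzyloxy)phenyl]prop-2-enoic pivalic anhydride | CC(C)(C)C(=O)OC(=O)/C=C/c1ccc(OCc2ccccc2)cc1 | intermediate (not isolated)
4 | (S)-4-benzyl-3-{(E)-3-[4-(benzyloxy)phenyl]prop-2-enoyl}-1,3-oxazolidin-2-one | O=C(/C=C/c1ccc(OCc2ccccc2)cc1)N1C(=O)OC[C@@H]1Cc1ccccc1 | intermediate
5 | 1-(benzyloxy)-4-bromobenzene | Brc1ccc(OCc2ccccc2)cc1 | starting material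
6 | [4-(benzyloxy)phenyl]magnesium bromide | Br[Mg]c1ccc(OCc2ccccc2)cc1 | intermediate (not isolated)
7 | (S)-4-benzyl-3-{3,3-bis[4-(benzyloxy)phenyl]propanoyl}-1,3-oxazolidin-2-one | O=C(CC(c1ccc(OCc2ccccc2)cc1)c1ccc(OCc2ccccc2)cc1)N1C(=O)OC[C@@H]1Cc1ccccc1 | intermediate
8 | tert-butyl bromoacetate | CC(C)(C)OC(=O)CBr | starting material
9 | sodium (Z)-enolate of 7 | [Na+].[O-]/C(=C\C(c1ccc(OCc2ccccc2)cc1)c1ccc(OCc2ccccc2)cc1)N1C(=O)OC[C@@H]1Cc1ccccc1 | intermediate (not isolated)
10 | tert-butyl (S)-3-{[(S)-4-benzyl-2-oxo-1,3-oxazolidin-3-yl]carbonyl}-4,4-bis[4-(benzyloxy)phenyl]butanoate | CC(C)(C)OC(=O)C[C@H](C(=O)N1C(=O)OC[C@@H]1Cc1ccccc1)C(c1ccc(OCc2ccccc2)cc1)c1ccc(OCc2ccccc2)cc1 | intermediate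
11 | 4-tert-butyl 1-methyl (S)-2-{bis[4-(benzyloxy)phenyl]methyl}butanedioate | COC(=O)[C@@H](CC(=O)OC(C)(C)C)C(c1ccc(OCc2ccccc2)cc1)c1ccc(OCc2ccccc2)cc1 | intermediate
12 | (S)-4,4-bis[4-(benzyloxy)phenyl]-3-(methoxycarbonyl)butanoic acid | COC(=O)[C@@H](CC(=O)O)C(c1ccc(OCc2ccccc2)cc1)c1ccc(OCc2ccccc2)cc1 | intermediate
13 | 4-(benzyloxy)phenol | Oc1ccc(OCc2ccccc2)cc1 | starting material
14 | 4-(benzyloxy)-2-chlorophenol | Oc1ccc(OCc2ccccc2)cc1Cl | intermediate
15 | 4-(benzyloxy)-2-bromo-6-chlorophenol | Oc1c(Cl)cc(OCc2ccccc2)cc1Br | intermediate
16 | [4-(benzyloxy)-2-bromo-6-chlorophenoxy]trimethylsilane | C[Si](C)(C)Oc1c(Cl)cc(OCc2ccccc2)cc1Br | intermediate (not isolated)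
17 | lithium 4-(benzyloxy)-2-chloro-6-(trimethylsilyl)phenoxide | [Li+].[O-]c1c(Cl)cc(OCc2ccccc2)cc1[Si](C)(C)C | intermediate (not isolated)
18 | 4-(benzyloxy)-2-chloro-6-(trimethylsilyl)phenyl trifluoromethanesulfonate | O=S(=O)(Oc1c(Cl)cc(OCc2ccccc2)cc1[Si](C)(C)C)C(F)(F)F | intermediate
19 | 2-bromo-5-methoxyphenol | COc1ccc(Br)c(O)c1 | starting material
20 | 2-(benzyloxy)-1-bromo-4-methoxybenzene | COc1ccc(Br)c(OCc2ccccc2)c1 | intermediate
21 | [2-(benzyloxy)-4-methoxyphenyl]lithium | [Li]c1ccc(OC)cc1OCc1ccccc1 | intermediate (not isolated)
22 | lithium [2-(benzyloxy)-4-methoxyphenyl]tri(propan-2-yloxy)borate | [Li+].COc1ccc([B-](OC(C)C)(OC(C)C)OC(C)C)c(OCc2ccccc2)c1 | intermediate (not isolated)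
23 | [2-(benzyloxy)-4-methoxyphenyl]boronic acid | COc1ccc(B(O)O)c(OCc2ccccc2)c1 | intermediate
24 | 5-(benzyloxy)-3-chloro-1,2-didehydrobenzene (the aryne) | ClC1=CC(OCc2ccccc2)=CC#C1 | intermediate (not isolated)
25 | methyl (S)-4-[4-(benzyloxy)-2-chloro-6-hydroxyphenyl]-2-{bis[4-(benzyloxy)phenyl]methyl}-4-oxobutanoate | COC(=O)[C@@H](CC(=O)c1c(O)cc(OCc2ccccc2)cc1Cl)C(c1ccc(OCc2ccccc2)cc1)c1ccc(OCc2ccccc2)cc1 | intermediate
26 | S-ethyl (S)-4-[4-(benzyloxy)-2-chloro-6-hydroxyphenyl]-2-{bis[4-(benzyloxy)phenyl]methyl}-4-oxobutanethioate | CCSC(=O)[C@@H](CC(=O)c1c(O)cc(OCc2ccccc2)cc1Cl)C(c1ccc(OCc2ccccc2)cc1)c1ccc(OCc2ccccc2)cc1 | intermediate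
27 | S-ethyl (R)-2-[7-(benzyloxy)-5-chloro-4-oxo-4H-chromen-3-yl]-3,3-bis[4-(benzyloxy)phenyl]propanethioate | CCSC(=O)[C@@H](c1coc2cc(OCc3ccccc3)cc(Cl)c2c1=O)C(c1ccc(OCc2ccccc2)cc1)c1ccc(OCc2ccccc2)cc1 | intermediate
28 | (R)-1-[2-(benzyloxy)-4-methoxyphenyl]-2-[7-(benzyloxy)-5-chloro-4-oxo-4H-chromen-3-yl]-3,3-bis[4-(benzyloxy)phenyl]propan-1-one | COc1ccc(C(=O)[C@@H](c2coc3cc(OCc4ccccc4)cc(Cl)c3c2=O)C(c2ccc(OCc3ccccc3)cc2)c2ccc(OCc3ccccc3)cc2)c(OCc2ccccc2)c1 | intermediate
29 | (R)-2-(7-hydroxy-4-oxo-4H-chromen-3-yl)-1-(2-hydroxy-4-methoxyphenyl)-3,3-bis(4-hydroxyphenyl)propan-1-one | COc1ccc(C(=O)[C@@H](c2coc3cc(O)ccc3c2=O)C(c2ccc(O)cc2)c2ccc(O)cc2)c(O)c1 | target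

## Step count and least certain steps

Total step count: 15. Longest linear sequence: 10 steps (steps 1–5 and 11–15, from 1 to 29).

Step 11 (key step). The most likely failure is interception of the aryl anion by a proton (from the acid, from HF-bound proton, or from the α-methylene of the aryl ester just formed) before the acyl shift, which would stop the sequence at simple O-arylation. Next in likelihood is slow loss of configuration at the ester α-carbon during a long, hot exposure to fluoride and phenoxide, and then a minor share of addition at the chlorine-proximal aryne carbon. The fallback avoids the aryne and the basic medium. It sets out from 12: Friedel–Crafts acylation of 5-chlororesorcinol with the free acid under BF3·OEt2 at about 70 °C should give methyl (S)-4-(2-chloro-4,6-dihydroxyphenyl)-2-{bis[4-(benzyloxy)phenyl]methyl}-4-oxobutanoate F1. In that symmetrical nucleophile the two carbons flanked by hydroxyl and chlorine are equivalent and acylation between the two hydroxyls is disfavoured. Benzylation with BnBr and K2CO3 in acetone then alkylates the non-chelated hydroxyl (and any phenol that the Lewis acid has freed from its benzyl group) but not the chelated one, and so returns to the route at 25.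

Step 12. The exchange may be slow at an ester flanked by a diarylmethyl group, which invites competing addition of aluminium-bound methyl or thiolate to the ketone, cleavage of benzyl ethers by the Lewis acid–thiol pair, or partial epimerisation at the activated α-carbon. The fallback sets out from 25: hydrolysis with Me3SnOH in 1,2-dichloroethane at 80 °C should give (S)-4-[4-(benzyloxy)-2-chloro-6-hydroxyphenyl]-2-{bis[4-(benzyloxy)phenyl]methyl}-4-oxobutanoic acid F2, and carbodiimide coupling (EDC·HCl, HOBt, EtSH, CH2Cl2, 0 °C) returns to the route at 26.

Step 13. Formylation of a methylene next to a congested carbon may be incomplete, and prolonged heating with the Lewis acid could enolise the thioester and erode the configuration. The fallback changes both the order and the one-carbon reagent and sets out from 25. Heating with N,N-dimethylformamide dimethyl acetal in toluene at 90 °C (enaminone formation, then cyclisation with loss of dimethylamine) should give methyl (R)-2-[7-(benzyloxy)-5-chloro-4-oxo-4H-chromen-3-yl]-3,3-bis[4-(benzyloxy)phenyl]propanoate F3. Me3SnOH hydrolysis then gives (R)-2-[7-(benzyloxy)-5-chloro-4-oxo-4H-chromen-3-yl]-3,3-bis[4-(benzyloxy)phenyl]propanoic acid F4, and EDC·HCl, HOBt and EtSH return to the route at 27.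

Step 14. With an α-branched acyl group and an ortho-substituted boronic acid, transmetalation may be slower than decarbonylation of the acylpalladium species or protodeboronation of the electron-rich boronic acid. The fallback is a Fukuyama coupling and sets out from 27 and 20. Compound 20 is lithiated to 21 as in step 10 and transmetalated with ZnCl2 to [2-(benzyloxy)-4-methoxyphenyl]zinc chloride F5, which with 27 and PdCl2(PPh3)2 in THF–toluene at rt should return to the route at 28 without copper and without base.

Step 15. Saturation of the chromone C2=C3 bond may set in before hydrodechlorination is complete, and acetate may slowly epimerise the free ketone. The fallback separates the two tasks and avoids hydrogen gas; it sets out from 28. Homogeneous hydrodechlorination (Pd(OAc)2, P(C6H11)3, HCO2Na, DMF, 80 °C) should give (R)-1-[2-(benzyloxy)-4-methoxyphenyl]-2-[7-(benzyloxy)-4-oxo-4H-chromen-3-yl]-3,3-bis[4-(benzyloxy)phenyl]propan-1-one F6. Lewis-acid debenzylation with BCl3 and pentamethylbenzene in CH2Cl2 at −78 °C, which spares the non-chelated methyl ether, then returns to the route at 29.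

## Further compounds

F1 | step 11 | methyl (S)-4-(2-chloro-4,6-dihydroxyphenyl)-2-{bis[4-(benzyloxy)phenyl]methyl}-4-oxobutanoate | COC(=O)[C@@H](CC(=O)c1c(O)cc(O)cc1Cl)C(c1ccc(OCc2ccccc2)cc1)c1ccc(OCc2ccccc2)cc1
F2 | step 12 | (S)-4-[4-(benzyloxy)-2-chloro-6-hydroxyphenyl]-2-{bis[4-(benzyloxy)phenyl]methyl}-4-oxobutanoic acid | OC(=O)[C@@H](CC(=O)c1c(O)cc(OCc2ccccc2)cc1Cl)C(c1ccc(OCc2ccccc2)cc1)c1ccc(OCc2ccccc2)cc1
F3 | step 13 | methyl (R)-2-[7-(benzyloxy)-5-chloro-4-oxo-4H-chromen-3-yl]-3,3-bis[4-(benzyloxy)phenyl]propanoate | COC(=O)[C@@H](c1coc2cc(OCc3ccccc3)cc(Cl)c2c1=O)C(c1ccc(OCc2ccccc2)cc1)c1ccc(OCc2ccccc2)cc1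
F4 | step 13 | (R)-2-[7-(benzyloxy)-5-chloro-4-oxo-4H-chromen-3-yl]-3,3-bis[4-(benzyloxy)phenyl]propanoic acid | OC(=O)[C@@H](c1coc2cc(OCc3ccccc3)cc(Cl)c2c1=O)C(c1ccc(OCc2ccccc2)cc1)c1ccc(OCc2ccccc2)cc1
F5 | step 14 | [2-(benzyloxy)-4-methoxyphenyl]zinc chloride | COc1ccc([Zn]Cl)c(OCc2ccccc2)c1
F6 | step 15 | (R)-1-[2-(benzyloxy)-4-methoxyphenyl]-2-[7-(benzyloxy)-4-oxo-4H-chromen-3-yl]-3,3-bis[4-(benzyloxy)phenyl]propan-1-one | COc1ccc(C(=O)[C@@H](c2coc3cc(OCc4ccccc4)ccc3c2=O)C(c2ccc(OCc3ccccc3)cc2)c2ccc(OCc3ccccc3)cc2)c(OCc2ccccc2)c1
A1 | alternative 1 | 2-[7-(benzyloxy)-4-oxo-4H-chromen-3-yl]-1-(2,4-dimethoxyphenyl)-3-hydroxyprop-2-en-1-one | COc1ccc(C(=O)C(=CO)c2coc3cc(OCc4ccccc4)ccc3c2=O)c(OC)c1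
A2 | alternative 1 | phenol | Oc1ccccc1
A3 | alternative 1 | (R)-2-[7-(benzyloxy)-4-oxo-4H-chromen-3-yl]-1-(2,4-dimethoxyphenyl)-3,3-bis(4-hydroxyphenyl)propan-1-one | COc1ccc(C(=O)[C@@H](c2coc3cc(OCc4ccccc4)ccc3c2=O)C(c5ccc(O)cc5)c6ccc(O)cc6)c(OC)c1
A4 | alternative 2 | 4-(benzyloxy)-2-{[(E)-3-[2-(benzyloxy)-4-methoxybenzoyl]-4,4-bis[4-(benzyloxy)phenyl]but-2-en-1-yl]oxy}benzaldehyde | COc1ccc(C(=O)/C(=C/COc2cc(OCc3ccccc3)ccc2C=O)C(c2ccc(OCc3ccccc3)cc2)c2ccc(OCc3ccccc3)cc2)c(OCc2ccccc2)c1
A5 | alternative 2 | (R)-1-[2-(benzyloxy)-4-methoxyphenyl]-2-[(S)-7-(benzyloxy)-4-oxochroman-3-yl]-3,3-bis[4-(benzyloxy)phenyl]propan-1-one | COc1ccc(C(=O)[C@@H]([C@H]2COc3cc(OCc4ccccc4)ccc3C2=O)C(c5ccc(OCc6ccccc6)cc5)c7ccc(OCc8ccccc8)cc7)c(OCc9ccccc9)c1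
A6 | alternative 3 | (R)-4-[7-(benzyloxy)-4-oxo-4H-chromen-3-yl]-5,5-bis[4-(benzyloxy)phenyl]pent-1-yn-3-one | C#CC(=O)[C@@H](c1coc2cc(OCc3ccccc3)ccc2c1=O)C(c1ccc(OCc2ccccc2)cc1)c1ccc(OCc2ccccc2)cc1
A7 | alternative 3 | 1,3-dimethoxy-1-(trimethylsilyloxy)buta-1,3-diene | COC(=C)C=C(OC)O[Si](C)(C)C
A8 | alternative 3 | (R)-2-[7-(benzyloxy)-4-oxo-4H-chromen-3-yl]-3,3-bis[4-(benzyloxy)phenyl]-1-(2-hydroxy-4-methoxyphenyl)propan-1-one | COc1ccc(C(=O)[C@@H](c2coc3cc(OCc4ccccc4)ccc3c2=O)C(c5ccc(OCc6ccccc6)cc5)c7ccc(OCc8ccccc8)cc7)c(O)c1
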